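## Analysis of the target

Target 15 is a dibenzylbutyrolactone lignan. Its core is an oxolan-2-one (O1, carbonyl C2, C3, C4, C5). C3 carries a 4-hydroxy-3-methoxybenzyl group through the benzylic carbon C7. C4 carries the carbinol carbon C7', which bears a hydroxyl and a 3,4-dimethoxyphenyl ring. These atom labels are kept for the open-chain intermediates.

There are three contiguous stereocentres: C3 (R), C4 (R) and C7' (S). The two ring substituents are trans. C4 and C7' are syn in the aldol sense when the chain C5–C4–C7'–aryl is drawn as a zigzag.

The sensitive group is the secondary benzylic alcohol on an electron-rich ring. In acid it ionises, leading to elimination or Friedel–Crafts closure onto the other arene, and it can be lost on hydrogenolysis. O7' is also γ to C2, so under base it can open the lactone and reclose to the isomeric lactone. The free phenol and the C3–H next to the carbonyl matter less, because the trans lactone is the stable one.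

The synthesis is hard because the hydroxyl sits on the C4 side chain, not the C3 one. The usual aldol of a β-benzyl lactone enolate therefore cannot place it, and the exocyclic C4/C7' relation needs acyclic stereocontrol. Two carboxyl-level carbons, C2 and C5, must also be told apart.

The strategy rests on the position of C4 between C7' and C5. With C7' as a ketone and C5 as an ester, C4 is the α-carbon of a β-keto ester and loses its configurational stability. One catalyst-controlled reduction of the C7' ketone can then fix C7' and C4 together, beside a C3 centre that is already in place and not acidic.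

## Retrosynthetic reasoning

**15 back to 14 and 13.** The last two operations only uncover oxygen atoms: the O–Si bond at C7' and the O–benzyl bond at the phenol. The phenol travels as a benzyl ether because it must pass alkoxide, amide-base and hydride steps. The carbinol travels as a silyl ether that leaves under buffered fluoride, since free 15 tolerates neither acid nor base. The benzyl group goes first (13 to 14), so that hydrogenolysis meets a hindered silyl ether at C7' and not a free benzylic alcohol. The silyl group goes last (14 to 15).

**13 back to 12.** The lactone bond O1–C2 is cut, giving the γ-hydroxy tert-butyl ester 12. This opening turns C2–C3–C4–C5 into a succinate chain with two carboxyl-level ends, which is what the earlier chemistry builds. Both O5 and O7' are γ to C2 and either could close a five-membered lactone; this is why O7' is silylated in 12. The closure is planned as a separate step under weak acid and is not left to the alkoxide of the preceding reduction. A lactone formed while hydride is present would be reduced further, and a free alkoxide at O5 could pull the silyl group over from O7' across the 1,3-diol.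

**12 back to 11.** C5 is returned to the carboxyl level as a methyl ester. With a tert-butyl ester on C2 and a methyl ester on C5, a mild hydride donor can reduce C5 alone.

**11 back to 10.** Only the O–Si bond is removed. The silyl group is put on directly after the hydroxyl is created, before any step in which that hydroxyl could attack C2.

**10 back to 9.** This is the strategic cut: the C7'–H bond. Removing it gives the aryl ketone 9, in which C4 lies between ketone and methyl ester. Compound 9 can be used as a mixture of C4 epimers, because the two interconvert through the enol. The forward reduction must deliver hydride to one face of the ketone, which sets C7', and must consume one C4 epimer much faster than the other, which sets C4. No carbon–carbon bond is formed here; the gain is two stereocentres from one catalytic step on a substrate whose only fixed centre is C3. The tert-butyl ester on C2 is kept because its bulk should stop the new hydroxyl from closing on C2.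

**9 back to 6 and 7.** The C4–C7' bond is cut between the ester α-carbon and the aroyl carbon. In the forward sense the enolate of the methyl ester in 6 is acylated by the acid chloride 7. The cut is made here because it builds the β-keto ester in one step from an aroyl unit and a succinate. The two different esters of 6 also direct deprotonation to the CH2 next to the methyl ester and away from the C3 stereocentre. The configuration at C4 does not matter at this stage.

**6 back to 5 and 4.** The methyl ester of 6 comes from the free acid 5. The C3–H and C7–H bonds of 5 come from hydrogenation of the C3=C7 alkene of 4. C3 is thus set by asymmetric catalysis on a substrate whose free carboxyl group can bind the metal.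

**4 back to 1 and 2.** The C3=C7 bond is cut by a Stobbe condensation of aldehyde 1 with diester 2. The Stobbe reaction differentiates the two carboxyls without extra steps. The conjugated one keeps its tert-butyl ester and becomes C2. The other emerges as the free acid, which becomes first the directing group for hydrogenation and then the methyl ester that ends as C5.

## Alternatives that were turned down

**Alternative 1: enantioselective Baeyer–Villiger expansion of a cyclobutanone.**
- Disconnection: the ring oxygen O1 is taken out from between C2 and C5, leading to 3-[(S)-(tert-butyldimethylsilyloxy)(3,4-dimethoxyphenyl)methyl]cyclobutan-1-one A1. The C3–C7 bond is cut second.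
- Forward key step: A1 is oxidised with aqueous hydrogen peroxide and a chiral phosphoric acid. One of the two ring CH2 groups migrates to oxygen and gives the lactone A2, which lacks the C3 substituent. The enolate of A2 is then alkylated with the benzylic bromide A3, trans to the C4 substituent.
- For: the regiochemistry of the oxidation is unambiguous, since both migrating carbons are CH2. The trans alkylation of a 4-substituted lactone enolate is probably the most dependable stereocontrol in this family, more dependable for C3 than a new hydrogenation. The aryl unit on C3 enters late, which would suit analogues better than the chosen route.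
- Against: A1 already holds the C7' centre, which needs its own asymmetric step. The catalyst must tell apart two CH2 groups that differ only through a remote, branched, already chiral substituent, so the outcome is a matched or mismatched double induction. The silylated electron-rich benzylic ether is exposed to Brønsted acid and peroxide. A1 itself needs a ketene cycloaddition, a dehalogenation and installation of the carbinol.
- Comparison: this route needs two independent enantioselective operations, C7' then C4, and more steps to reach the key substrate. The chosen route sets C4 and C7' in one operation in which the mechanism enforces their mutual relation.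

**Alternative 2: formaldehyde aldol with lactonisation of a γ-keto ester.**
- Disconnection: the C4–C5 and O1–C2 bonds are cut and C5 is removed as formaldehyde A5. This leads to methyl (2R)-2-[4-(benzyloxy)-3-methoxybenzyl]-4-(3,4-dimethoxyphenyl)-4-oxobutanoate A4.
- Forward key step: the enolate of the aryl ketone in A4 adds to A5 and the new alkoxide closes on the methyl ester, giving the keto lactone A6. Ketone reduction and debenzylation follow.
- For: the key step makes a carbon–carbon bond and the ring at once. No ester differentiation, silyl group or separate lactonisation is needed. C4 is α to the ketone in A6 and settles trans by equilibration. On step count it is stronger than the chosen route, by perhaps three steps.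
- Against: the key step does nothing for C7'. The later reduction of A6 must find the (S) face with only C4 to guide it, or needs a second catalyst-controlled step. The key step also has low-barrier side channels: intramolecular O-acylation of the ketone enolate by the ester, loss of water from the aldol to an enone, and a second hydroxymethylation at C4. The C3–H next to the ester is exposed to the base as well.
- Comparison: this route is shorter, but it leaves the stereochemical crux to a separate reduction and rests on a less predictable carbon–carbon bond formation. The chosen route forms its carbon–carbon bonds by a Stobbe condensation and an enolate acylation, and concentrates the risk in one well-understood catalytic reduction that sets C4 and C7' together.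

**Alternative 3: invertive opening of a cyclopropane-fused lactone by water.**
- Disconnection: the C7'–O and C3–H bonds are cut and the C3–C7' bond is restored, giving the bicyclic lactone A7.
- Forward key step: Sc(OTf)3 binds the lactone carbonyl of A7. Water attacks the aryl-bearing cyclopropane carbon anti to its bond to C3, and the resulting enolate is protonated at C3. This gives A8, the target as its phenol silyl ether. One desilylation finishes the route.
- For: a stereospecific substitution would carry the cyclopropane configuration into C7'. All carbons and the ring are already in place and there is one protecting group. The endgame after the key intermediate is shorter than in the chosen route.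
- Against: A7 has three contiguous stereocentres, one of them quaternary. Its assembly by intramolecular cyclopropanation would need a metal carbene with an adjacent CH2 group, which is prone to 1,2-hydride shift. A single acceptor is weak activation, while the dimethoxyphenyl donor is strong enough to favour ionisation to a benzylic cation. Ionisation would erase the inversion and invite capture by the other arene or elimination, and water is a weak nucleophile. Protonation of the enolate anti to the C4 substituent would give the cis lactone, so C3 would need a later epimerisation.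
- Comparison: the difficulty is moved into the synthesis of A7, and the stereospecificity of the key step is doubtful for exactly this donor. The chosen route controls C7' by the catalyst, not by a substitution at a centre that ionises easily.

Key step: step 5

Assumption: (S,S)-Et-DuPHOS is taken as the ligand antipode that gives the (R) acid 5, and (S,S)-TsDPEN as the one that gives the (S) carbinol; if a first run shows the opposite sense, the mirror-image ligand is used and nothing else changes.

## Route

Step 1
Reactants: 1 4-(benzyloxy)-3-methoxybenzaldehyde (O-benzylvanillin); 2 di-tert-butyl butanedioate (di-tert-butyl succinate)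
Product: 4 (3E)-4-[4-(benzyloxy)-3-methoxyphenyl]-3-(tert-butoxycarbonyl)but-3-enoic acid, via paraconate lactone 3 (not isolated)
Conditions: KOtBu (1.3 equiv), t-BuOH, reflux; then aq HCl
Reagents that add atoms: none
Why: Stobbe condensation: the succinate enolate adds to the aldehyde, the aldolate closes on the distal ester to lactone 3, and E1cB opening gives the half-ester in which the conjugated carboxyl keeps its tert-butyl group and the other is free, the (E) alkene being the more stable one; tert-butyl esters suppress Claisen self-condensation of 2.

Step 2
Reactants: 4 (3E)-4-[4-(benzyloxy)-3-methoxyphenyl]-3-(tert-butoxycarbonyl)but-3-enoic acid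
Product: 5 (3R)-4-[4-(benzyloxy)-3-methoxyphenyl]-3-(tert-butoxycarbonyl)butanoic acid
Conditions: [Rh(cod)((S,S)-Et-DuPHOS)]BF4 (1 mol%), H2 (5 bar), NaOMe (0.1 equiv), MeOH, 25 °C
Reagents that add atoms: none
Why: Rhodium–bisphosphine asymmetric hydrogenation of a Stobbe-derived itaconate half-ester: carboxylate and alkene chelate the cationic monovalent rhodium and H2 adds to one alkene face, which sets C3 as R; the homogeneous catalyst leaves the benzyl ether and the arenes alone.

Step 3
Reactants: 5 (3R)-4-[4-(benzyloxy)-3-methoxyphenyl]-3-(tert-butoxycarbonyl)butanoic acid
Product: 6 1-tert-butyl 4-methyl (2R)-2-[4-(benzyloxy)-3-methoxybenzyl]butanedioate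
Conditions: MeI, K2CO3, DMF, 25 °C
Reagents that add atoms: iodomethane, CI
Why: Carboxylate O-alkylation (SN2) under a weak base that cannot enolise the tert-butyl ester, so C3 keeps its configuration; the free carboxyl becomes the small, reducible ester that ends as C5.

Step 4
Reactants: 6 1-tert-butyl 4-methyl (2R)-2-[4-(benzyloxy)-3-methoxybenzyl]butanedioate; 7 3,4-dimethoxybenzoyl chloride
Product: 9 1-tert-butyl 4-methyl (2R)-2-[4-(benzyloxy)-3-methoxybenzyl]-3-(3,4-dimethoxybenzoyl)butanedioate as both C3 epimers, via lithium enolate 8 (not isolated)
Conditions: LiN(SiMe3)2 (2.1 equiv), THF, −78 °C; then 7 (1.05 equiv), −78 °C; aq NH4Cl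
Reagents that add atoms: none
Why: Crossed Claisen-type C-acylation of an ester enolate: the amide base takes a proton from the unhindered CH2 beside the methyl ester and not the tertiary C–H beside the tert-butyl ester, so the (R) centre is untouched, and the second equivalent of base holds the acidic product as its enolate until work-up; the new centre (lactone C4) forms as both epimers, which the next step is designed to accept.

Step 5
Reactants: 9 1-tert-butyl 4-methyl (2R)-2-[4-(benzyloxy)-3-methoxybenzyl]-3-(3,4-dimethoxybenzoyl)butanedioate (both C3 epimers)
Product: 10 1-tert-butyl 4-methyl (2R,3S)-2-[4-(benzyloxy)-3-methoxybenzyl]-3-[(S)-(3,4-dimethoxyphenyl)(hydroxy)methyl]butanedioate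
Conditions: RuCl(p-cymene)[(S,S)-TsDPEN] (2 mol%), HCO2H/Et3N (5:2), DMF, 30 °C
Reagents that add atoms: none
Why: Formate turns the precatalyst into the 18-electron ruthenium hydride with an N–H ligand, which passes hydride to the ketone carbon and the N–H proton to the ketone oxygen through a six-membered outer-sphere transition state; the substrate never binds the metal and no ring closes. The closest known reaction type is the Noyori–Ikariya asymmetric transfer hydrogenation of α-substituted β-aryl β-keto esters and amides under dynamic kinetic resolution. The carbinol centre is set by the catalyst: the dimethoxyphenyl ring lies under the η6-cymene (CH–π contact), so the (S,S) diamine should deliver hydride to the face that gives the (S) alcohol, the same sense as for acetophenone because aryl outranks the alkyl branch here too. Lactone C4 is set by the kinetic resolution: its hydrogen sits between ketone and ester, so the two epimers of 9 interconvert through the enol in the triethylammonium formate medium, and only the epimer that can hold its bulky C3 branch anti to the incoming hydride on the catalyst-chosen face (Felkin–Anh) should be reduced quickly, which gives the syn relation of C4 and C7'. The step needs epimerisation to outrun reduction and the syn transition state to win; the double activation of C4–H and the slow reduction of an electron-rich aryl ketone serve the first, and the size difference between the C3 branch and the flat methyl ester serves the second. C3 is not at risk, since its hydrogen is activated only by the tert-butyl ester. The new hydroxyl cannot close on the methyl ester (a four-membered ring) and the bulk of the tert-butyl ester should keep it from closing on C2 in this weakly acidic medium.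

Step 6
Reactants: 10 1-tert-butyl 4-methyl (2R,3S)-2-[4-(benzyloxy)-3-methoxybenzyl]-3-[(S)-(3,4-dimethoxyphenyl)(hydroxy)methyl]butanedioate
Product: 11 1-tert-butyl 4-methyl (2R,3S)-2-[4-(benzyloxy)-3-methoxybenzyl]-3-[(S)-(tert-butyldimethylsilyloxy)(3,4-dimethoxyphenyl)methyl]butanedioate
Conditions: TBSOTf (1.3 equiv), 2,6-lutidine (2.5 equiv), CH2Cl2, −78 → −40 °C
Reagents that add atoms: tert-butyldimethylsilyl trifluoromethanesulfonate, CC(C)(C)[Si](C)(C)OS(=O)(=O)C(F)(F)F
Why: Silyl triflate silylation of a hindered secondary alcohol; low temperature and the hindered base keep the tert-butyl ester and the benzylic C–O bond intact, and no stereocentre is touched.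

Step 7
Reactants: 11 1-tert-butyl 4-methyl (2R,3S)-2-[4-(benzyloxy)-3-methoxybenzyl]-3-[(S)-(tert-butyldimethylsilyloxy)(3,4-dimethoxyphenyl)methyl]butanedioate
Product: 12 tert-butyl (2R,3R,4S)-2-[4-(benzyloxy)-3-methoxybenzyl]-4-(tert-butyldimethylsilyloxy)-4-(3,4-dimethoxyphenyl)-3-(hydroxymethyl)butanoate
Conditions: LiBH4 (2 equiv), MeOH (2 equiv), THF, 0 → 25 °C; aq NH4Cl
Reagents that add atoms: none
Why: Chemoselective ester reduction: LiBH4 reduces methyl esters but is slow with tert-butyl esters, so only C5 goes to the alcohol; the boron-bound alkoxide is a poor nucleophile and should not close on the hindered ester while hydride is present.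

Step 8
Reactants: 12 tert-butyl (2R,3R,4S)-2-[4-(benzyloxy)-3-methoxybenzyl]-4-(tert-butyldimethylsilyloxy)-4-(3,4-dimethoxyphenyl)-3-(hydroxymethyl)butanoate
Product: 13 (3R,4R)-3-[4-(benzyloxy)-3-methoxybenzyl]-4-[(S)-(tert-butyldimethylsilyloxy)(3,4-dimethoxyphenyl)methyl]oxolan-2-one
Conditions: PPTS (0.2 equiv), toluene, 80 °C
Reagents that add atoms: none
Why: Acid-catalysed lactonisation (intramolecular transesterification, 5-exo-trig) of a γ-hydroxy tert-butyl ester with loss of tert-butanol; the pyridinium acid in an aprotic solvent should be too weak to ionise or desilylate the C7' ether, and with O7' blocked only O5 can close, giving the trans lactone with C3 and C4 unchanged.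

Step 9
Reactants: 13 (3R,4R)-3-[4-(benzyloxy)-3-methoxybenzyl]-4-[(S)-(tert-butyldimethylsilyloxy)(3,4-dimethoxyphenyl)methyl]oxolan-2-one
Product: 14 (3R,4R)-4-[(S)-(tert-butyldimethylsilyloxy)(3,4-dimethoxyphenyl)methyl]-3-(4-hydroxy-3-methoxybenzyl)oxolan-2-one
Conditions: H2 (1 atm), 10% Pd/C, EtOAc, 25 °C
Reagents that add atoms: none
Why: Hydrogenolysis of an aryl benzyl ether on palladium; in neutral ethyl acetate this should be much faster than cleavage of the hindered, silylated benzylic C7'–O bond, and the reaction is stopped once 13 is consumed.

Step 10
Reactants: 14 (3R,4R)-4-[(S)-(tert-butyldimethylsilyloxy)(3,4-dimethoxyphenyl)methyl]-3-(4-hydroxy-3-methoxybenzyl)oxolan-2-one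
Product: 15 (3R,4R)-4-[(S)-(3,4-dimethoxyphenyl)(hydroxy)methyl]-3-(4-hydroxy-3-methoxybenzyl)oxolan-2-one
Conditions: HF·pyridine, pyridine, THF, 0 → 25 °C
Reagents that add atoms: none
Why: Fluoride-driven desilylation; the buffered, non-basic medium avoids alkoxide- or phenoxide-induced translactonisation (O7' onto C2) and is too weakly acidic to ionise C7'.

## Compound list

1 | 4-(benzyloxy)-3-methoxybenzaldehyde (O-benzylvanillin) | COc1cc(C=O)ccc1OCc1ccccc1 | starting material
2 | di-tert-butyl butanedioate (di-tert-butyl succinate) | CC(C)(C)OC(=O)CCC(=O)OC(C)(C)C | starting material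
3 | tert-butyl 2-[4-(benzyloxy)-3-methoxyphenyl]-5-oxooxolane-3-carboxylate (paraconate lactone, racemic, both diastereomers) | COc1cc(C2OC(=O)CC2C(=O)OC(C)(C)C)ccc1OCc1ccccc1 | intermediate (not isolated)
4 | (3E)-4-[4-(benzyloxy)-3-methoxyphenyl]-3-(tert-butoxycarbonyl)but-3-enoic acid | COc1cc(/C=C(\CC(=O)O)C(=O)OC(C)(C)C)ccc1OCc1ccccc1 | intermediate
5 | (3R)-4-[4-(benzyloxy)-3-methoxyphenyl]-3-(tert-butoxycarbonyl)butanoic acid | COc1cc(C[C@H](CC(=O)O)C(=O)OC(C)(C)C)ccc1OCc1ccccc1 | intermediate
6 | 1-tert-butyl 4-methyl (2R)-2-[4-(benzyloxy)-3-methoxybenzyl]butanedioate | COc1cc(C[C@H](CC(=O)OC)C(=O)OC(C)(C)C)ccc1OCc1ccccc1 | intermediate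
7 | 3,4-dimethoxybenzoyl chloride | COc1ccc(C(=O)Cl)cc1OC | starting material
8 | lithium (3R)-4-[4-(benzyloxy)-3-methoxyphenyl]-3-(tert-butoxycarbonyl)-1-methoxybut-1-en-1-olate (enolate of 6, alkene geometry not defined) | COc1cc(C[C@H](C=C([O-])OC)C(=O)OC(C)(C)C)ccc1OCc1ccccc1.[Li+] | intermediate (not isolated)
9 | 1-tert-butyl 4-methyl (2R)-2-[4-(benzyloxy)-3-methoxybenzyl]-3-(3,4-dimethoxybenzoyl)butanedioate, both C3 epimers | COc1cc(C[C@H](C(C(=O)OC)C(=O)c2ccc(OC)c(OC)c2)C(=O)OC(C)(C)C)ccc1OCc1ccccc1 | intermediate (precursor of the key step)
10 | 1-tert-butyl 4-methyl (2R,3S)-2-[4-(benzyloxy)-3-methoxybenzyl]-3-[(S)-(3,4-dimethoxyphenyl)(hydroxy)methyl]butanedioate | COc1cc(C[C@H]([C@H](C(=O)OC)[C@H](O)c2ccc(OC)c(OC)c2)C(=O)OC(C)(C)C)ccc1OCc1ccccc1 | intermediate (product of the key step)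
11 | 1-tert-butyl 4-methyl (2R,3S)-2-[4-(benzyloxy)-3-methoxybenzyl]-3-[(S)-(tert-butyldimethylsilyloxy)(3,4-dimethoxyphenyl)methyl]butanedioate | COc1cc(C[C@H]([C@H](C(=O)OC)[C@H](O[Si](C)(C)C(C)(C)C)c2ccc(OC)c(OC)c2)C(=O)OC(C)(C)C)ccc1OCc1ccccc1 | intermediate
12 | tert-butyl (2R,3R,4S)-2-[4-(benzyloxy)-3-methoxybenzyl]-4-(tert-butyldimethylsilyloxy)-4-(3,4-dimethoxyphenyl)-3-(hydroxymethyl)butanoate | COc1cc(C[C@H]([C@H](CO)[C@H](O[Si](C)(C)C(C)(C)C)c2ccc(OC)c(OC)c2)C(=O)OC(C)(C)C)ccc1OCc1ccccc1 | intermediate
13 | (3R,4R)-3-[4-(benzyloxy)-3-methoxybenzyl]-4-[(S)-(tert-butyldimethylsilyloxy)(3,4-dimethoxyphenyl)methyl]oxolan-2-one | COc1cc(C[C@H]2C(=O)OC[C@@H]2[C@H](O[Si](C)(C)C(C)(C)C)c2ccc(OC)c(OC)c2)ccc1OCc1ccccc1 | intermediate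
14 | (3R,4R)-4-[(S)-(tert-butyldimethylsilyloxy)(3,4-dimethoxyphenyl)methyl]-3-(4-hydroxy-3-methoxybenzyl)oxolan-2-one | COc1cc(C[C@H]2C(=O)OC[C@@H]2[C@H](O[Si](C)(C)C(C)(C)C)c2ccc(OC)c(OC)c2)ccc1O | intermediate
15 | (3R,4R)-4-[(S)-(3,4-dimethoxyphenyl)(hydroxy)methyl]-3-(4-hydroxy-3-methoxybenzyl)oxolan-2-one | COc1cc(C[C@H]2C(=O)OC[C@@H]2[C@H](O)c2ccc(OC)c(OC)c2)ccc1O | target

## Step count and least certain steps

Total: 10 steps. Longest linear sequence: 10 steps, from 1 to 15; compounds 2 and 7 enter as purchased materials.

**Step 5 (key step).** The most likely failure is incomplete convergence. Epimerisation at C4 of this α-branched keto ester may fall behind reduction, or the catalyst-chosen face may pair better with the other C4 epimer, so that anti or C4-epimeric alcohols form alongside 10. Long exposure to the formic acid medium could also dehydrate the electron-rich benzylic alcohol. Fallback, setting out from 9: chelation-controlled reduction with Zn(BH4)2 in Et2O at −20 °C. Hydride adds to the zinc chelate of the keto ester anti to the C4 substituent, which should give only the two syn alcohols: 10 and its diastereomer 1-tert-butyl 4-methyl (2R,3R)-2-[4-(benzyloxy)-3-methoxybenzyl]-3-[(R)-(3,4-dimethoxyphenyl)(hydroxy)methyl]butanedioate F1. The two are separated by chromatography. F1 is oxidised back to 9 with Dess–Martin periodinane and recycled. The route is rejoined at 10.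

**Step 4.** The likely failures are O-acylation or double acylation of the enolate, consumption of the acid chloride by the excess amide base, and proton exchange that quenches the enolate before acylation. Fallback, setting out from 6: the enolate 8 is made with 1.05 equiv of LiN(SiMe3)2 and added to 3,4-dimethoxybenzaldehyde at −78 °C with a cold quench. This gives the aldol adduct 1-tert-butyl 4-methyl (2R)-2-[4-(benzyloxy)-3-methoxybenzyl]-3-[(3,4-dimethoxyphenyl)(hydroxy)methyl]butanedioate F2 as a mixture of diastereomers. Oxidation of F2 with Dess–Martin periodinane in CH2Cl2 gives 9, where the route is rejoined.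

**Step 2.** The likely failure is erosion of enantioselectivity. The bulky tert-butyl ester may disturb the carboxylate–alkene chelate on rhodium, and a minor (Z) isomer of 4 may react with the opposite sense. Fallback, setting out from 4: hydrogenation with the achiral complex [Rh(cod)(dppb)]BF4 in MeOH gives racemic 4-[4-(benzyloxy)-3-methoxyphenyl]-3-(tert-butoxycarbonyl)butanoic acid F3. F3 is resolved by preparative chromatography on a chiral stationary phase. The (R) enantiomer is 5, where the route is rejoined.

**Step 7.** The likely failure is slow reduction of the doubly α-branched methyl ester. Forcing conditions could then lead to closure of the alkoxide on C2 in the flask, with further reduction of the lactone or attack on the tert-butyl ester. Fallback, setting out from 11: selective cleavage of the methyl ester with Me3SnOH in 1,2-dichloroethane at 80 °C gives (2S,3R)-3-[4-(benzyloxy)-3-methoxybenzyl]-4-tert-butoxy-2-[(S)-(tert-butyldimethylsilyloxy)(3,4-dimethoxyphenyl)methyl]-4-oxobutanoic acid F4. The acid is reduced with BH3·THF at 0 °C, which leaves the tert-butyl ester, and gives 12, where the route is rejoined.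

**Step 8.** The likely failures are no closure on the hindered tert-butyl ester with so weak an acid, or, if a stronger acid is used, loss of the silyl group or ionisation at C7' before the ring closes. Fallback, setting out from 12: TMSOTf and 2,6-lutidine in CH2Cl2 at 0 °C convert the tert-butyl ester into a silyl ester and silylate O5, giving trimethylsilyl (2R,3R,4S)-2-[4-(benzyloxy)-3-methoxybenzyl]-4-(tert-butyldimethylsilyloxy)-4-(3,4-dimethoxyphenyl)-3-[(trimethylsilyloxy)methyl]butanoate F5, which is not isolated. A mild aqueous citric acid work-up removes both trimethylsilyl groups and gives (2R,3R,4S)-2-[4-(benzyloxy)-3-methoxybenzyl]-4-(tert-butyldimethylsilyloxy)-4-(3,4-dimethoxyphenyl)-3-(hydroxymethyl)butanoic acid F6. F6 is closed with EDC·HCl and DMAP in CH2Cl2 to 13, where the route is rejoined.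

## Further compounds

F1 | step 5 | 1-tert-butyl 4-methyl (2R,3R)-2-[4-(benzyloxy)-3-methoxybenzyl]-3-[(R)-(3,4-dimethoxyphenyl)(hydroxy)methyl]butanedioate | COc1cc(C[C@H]([C@@H](C(=O)OC)[C@@H](O)c2ccc(OC)c(OC)c2)C(=O)OC(C)(C)C)ccc1OCc1ccccc1
F2 | step 4 | 1-tert-butyl 4-methyl (2R)-2-[4-(benzyloxy)-3-methoxybenzyl]-3-[(3,4-dimethoxyphenyl)(hydroxy)methyl]butanedioate, mixture of diastereomers at C3 and the carbinol | COc1cc(C[C@H](C(C(=O)OC)C(O)c2ccc(OC)c(OC)c2)C(=O)OC(C)(C)C)ccc1OCc1ccccc1
F3 | step 2 | racemic 4-[4-(benzyloxy)-3-methoxyphenyl]-3-(tert-butoxycarbonyl)butanoic acid | COc1cc(CC(CC(=O)O)C(=O)OC(C)(C)C)ccc1OCc1ccccc1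
F4 | step 7 | (2S,3R)-3-[4-(benzyloxy)-3-methoxybenzyl]-4-tert-butoxy-2-[(S)-(tert-butyldimethylsilyloxy)(3,4-dimethoxyphenyl)methyl]-4-oxobutanoic acid | COc1cc(C[C@H]([C@H](C(=O)O)[C@H](O[Si](C)(C)C(C)(C)C)c2ccc(OC)c(OC)c2)C(=O)OC(C)(C)C)ccc1OCc1ccccc1
F5 | step 8 | trimethylsilyl (2R,3R,4S)-2-[4-(benzyloxy)-3-methoxybenzyl]-4-(tert-butyldimethylsilyloxy)-4-(3,4-dimethoxyphenyl)-3-[(trimethylsilyloxy)methyl]butanoate | COc1cc(C[C@H]([C@H](CO[Si](C)(C)C)[C@H](O[Si](C)(C)C(C)(C)C)c2ccc(OC)c(OC)c2)C(=O)O[Si](C)(C)C)ccc1OCc1ccccc1
F6 | step 8 | (2R,3R,4S)-2-[4-(benzyloxy)-3-methoxybenzyl]-4-(tert-butyldimethylsilyloxy)-4-(3,4-dimethoxyphenyl)-3-(hydroxymethyl)butanoic acid | COc1cc(C[C@H]([C@H](CO)[C@H](O[Si](C)(C)C(C)(C)C)c2ccc(OC)c(OC)c2)C(=O)O)ccc1OCc1ccccc1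
A1 | alternative 1 | 3-[(S)-(tert-butyldimethylsilyloxy)(3,4-dimethoxyphenyl)methyl]cyclobutan-1-one | O=C1CC(C1)[C@H](O[Si](C)(C)C(C)(C)C)c1ccc(OC)c(OC)c1
A2 | alternative 1 | (R)-4-[(S)-(tert-butyldimethylsilyloxy)(3,4-dimethoxyphenyl)methyl]oxolan-2-one | O=C1C[C@H](CO1)[C@H](O[Si](C)(C)C(C)(C)C)c1ccc(OC)c(OC)c1
A3 | alternative 1 | 1-(benzyloxy)-4-(bromomethyl)-2-methoxybenzene | COc1cc(CBr)ccc1OCc1ccccc1
A4 | alternative 2 | methyl (2R)-2-[4-(benzyloxy)-3-methoxybenzyl]-4-(3,4-dimethoxyphenyl)-4-oxobutanoate | COc1cc(C[C@H](CC(=O)c2ccc(OC)c(OC)c2)C(=O)OC)ccc1OCc1ccccc1
A5 | alternative 2 | formaldehyde | C=O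
A6 | alternative 2 | (3R,4R)-3-[4-(benzyloxy)-3-methoxybenzyl]-4-(3,4-dimethoxybenzoyl)oxolan-2-one | COc1cc(C[C@H]2C(=O)OC[C@@H]2C(=O)c2ccc(OC)c(OC)c2)ccc1OCc1ccccc1
A7 | alternative 3 | (1S,5R,6R)-1-[4-(tert-butyldimethylsilyloxy)-3-methoxybenzyl]-6-(3,4-dimethoxyphenyl)-3-oxabicyclo[3.1.0]hexan-2-one | COc1cc(C[C@@]23C(=O)OC[C@@H]2[C@@H]3c2ccc(OC)c(OC)c2)ccc1O[Si](C)(C)C(C)(C)C
A8 | alternative 3 | (3R,4R)-3-[4-(tert-butyldimethylsilyloxy)-3-methoxybenzyl]-4-[(S)-(3,4-dimethoxyphenyl)(hydroxy)methyl]oxolan-2-one | COc1cc(C[C@H]2C(=O)OC[C@@H]2[C@H](O)c2ccc(OC)c(OC)c2)ccc1O[Si](C)(C)C(C)(C)C
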